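## Retrosynthetic overview

1. The two formyl groups go on last (Vilsmeier–Haack) after desilylation; the bridged oxepane (C4–C7' bond, quaternary C4 and C7') is closed by an iron-hydride-initiated radical addition of the C4=CH2 alkene to a tethered o-quinone methide.
2. The C2–O–aryl bond comes from a palladium-catalysed allylic etherification that joins terpene carbonate 23 to salicylaldehyde 31; the isobutyl group enters by Grignard addition.
3. Terpene 23: cyclopentane last (intramolecular allylsilane–enal cyclisation), after iron-catalysed methylation of an enol triflate and a cuprate addition anti to the cyclopropane; cycloheptene before that (Knoevenagel closure).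
4. Cyclopropane first: rhodium-catalysed enantioselective intramolecular cyclopropanation of prenyl diazoacetate, chain-extended by Wittig reaction with keto-ester ylide 4.
5. Arene 31 from resorcinol by iridium-catalysed C–H borylation/oxidation and directed lithiation–formylation. Ring order: cyclopropane, cycloheptene, cyclopentane, (arene attached), oxepane.

Assumption and labels: the target is taken exactly as the given SMILES, (2R,4R,5R,6R,7R,7'S) with terpene carbons C1–C15 in aromadendrane numbering (C1=C10, C2–O, C4 quaternary, C6/C7/C11 cyclopropane), aryl carbons C1'–C6' and benzylic carbon C7'; the β-face is the face carrying H-5 and C11. The route is a proposal and has not been run.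

## Route

### Ylide 4

Step 1
Reactants: 1 methyl acetoacetate
Product: 2 methyl 4-bromo-3-oxobutanoate
Conditions: Br2 (1.0 equiv), CHCl3, 0 °C to rt, 16 h, then air purge
Reagents that add atoms: bromine, BrBr
Why: Ketone bromination under HBr equilibration settles on the thermodynamically preferred 4-bromo isomer of the β-keto ester.

Step 2
Reactants: 2 methyl 4-bromo-3-oxobutanoate
Product: 3 (4-methoxy-2,4-dioxobutyl)triphenylphosphonium bromide
Conditions: PPh3, toluene, rt, 12 h, filter
Reagents that add atoms: triphenylphosphine, c1ccc(cc1)P(c1ccccc1)c1ccccc1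
Why: SN2 quaternisation of the phosphine by the reactive α-bromo ketone (phosphonium salt formation).

Step 3
Reactants: 3 (4-methoxy-2,4-dioxobutyl)triphenylphosphonium bromide
Product: 4 methyl 3-oxo-4-(triphenyl-λ5-phosphanylidene)butanoate
Conditions: aq. Na2CO3, CH2Cl2, rt
Reagents that add atoms: none
Why: Deprotonation of the acidic α-phosphonio ketone gives the stabilised acyl ylide (Wittig reagent formation).

### Terpene fragment 23

Step 4
Reactants: 5 prenol (3-methylbut-2-en-1-ol); 6 bromoacetyl bromide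
Product: 8 3-methylbut-2-en-1-yl diazoacetate, via bromoacetate 7 (not isolated)
Conditions: NaHCO3, MeCN, 0 °C; filter, concentrate; then TsNHNHTs, DBU, THF, 0 °C
Reagents that add atoms: N,N'-ditosylhydrazine, Cc1ccc(cc1)S(=O)(=O)NNS(=O)(=O)c1ccc(C)cc1
Why: O-acylation followed by the Fukuyama diazoacetate synthesis (N-alkylation of the ditosylhydrazine, then loss of two sulfinates) gives the allyl diazoacetate without touching the alkene.

Step 5
Reactants: 8 3-methylbut-2-en-1-yl diazoacetate
Product: 9 (1R,5S)-6,6-dimethyl-3-oxabicyclo[3.1.0]hexan-2-one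
Conditions: Rh2(5R-MEPY)4, i.e. dirhodium tetrakis[methyl (5R)-2-oxopyrrolidine-5-carboxylate] (0.2 mol%), CH2Cl2, reflux, slow addition
Reagents that add atoms: none
Why: Chiral dirhodium carboxamidate-catalysed intramolecular cyclopropanation; the tether enforces the cis ring fusion and the catalyst pocket selects the (1R,5S) enantiomer, which fixes C6 and C7 of the target.

Step 6
Reactants: 9 (1R,5S)-6,6-dimethyl-3-oxabicyclo[3.1.0]hexan-2-one
Product: 10 (1R,5S)-6,6-dimethyl-3-oxabicyclo[3.1.0]hexan-2-ol (anomer mixture)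
Conditions: i-Bu2AlH (1.1 equiv), CH2Cl2, −78 °C; Rochelle salt
Reagents that add atoms: none
Why: Half-reduction of a γ-lactone stops at the aluminium hemiacetal at low temperature (lactone to lactol).

Step 7
Reactants: 10 (1R,5S)-6,6-dimethyl-3-oxabicyclo[3.1.0]hexan-2-ol; 4 methyl 3-oxo-4-(triphenyl-λ5-phosphanylidene)butanoate
Product: 11 methyl (4E)-5-[(1R,3S)-3-(hydroxymethyl)-2,2-dimethylcyclopropyl]-3-oxopent-4-enoate
Conditions: 4 (1.5 equiv), PhCO2H (10 mol%), toluene, 80 °C
Reagents that add atoms: none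
Why: Wittig olefination of the ring-opened hydroxy aldehyde by a stabilised acyl ylide gives the E-enone and brings in C9, C10, C1 and C2 in one step.

Step 8
Reactants: 11 methyl (4E)-5-[(1R,3S)-3-(hydroxymethyl)-2,2-dimethylcyclopropyl]-3-oxopent-4-enoate
Product: 12 methyl 5-[(1R,3S)-3-(hydroxymethyl)-2,2-dimethylcyclopropyl]-3-oxopentanoate
Conditions: Stryker's reagent [(Ph3P)CuH]6 (0.35 equiv), H2O (3 equiv), THF/benzene, rt
Reagents that add atoms: none
Why: Copper hydride conjugate reduction saturates only the enone C=C through a copper enolate, with no radical that could open the vinylcyclopropane.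

Step 9
Reactants: 12 methyl 5-[(1R,3S)-3-(hydroxymethyl)-2,2-dimethylcyclopropyl]-3-oxopentanoate
Product: 14 methyl (1S,7R)-8,8-dimethyl-4-oxobicyclo[5.1.0]oct-2-ene-3-carboxylate, via keto aldehyde 13 (not isolated)
Conditions: (COCl)2, DMSO, CH2Cl2, −78 °C; Et3N, −78 to 0 °C; then piperidine (20 mol%), AcOH (20 mol%), 4 Å MS, 0.01 M, rt; used crude
Reagents that add atoms: none
Why: Swern oxidation then intramolecular Knoevenagel condensation, the cis-cyclopropane holding the aldehyde (C5) and the β-keto ester methylene (C1) within reach for seven-membered ring closure.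

Step 10
Reactants: 14 methyl (1S,7R)-8,8-dimethyl-4-oxobicyclo[5.1.0]oct-2-ene-3-carboxylate; 15 (2-bromoprop-2-en-1-yl)trimethylsilane
Product: 18 methyl (1R,2S,7R)-8,8-dimethyl-4-{[(trifluoromethyl)sulfonyl]oxy}-2-[3-(trimethylsilyl)prop-1-en-2-yl]bicyclo[5.1.0]oct-3-ene-3-carboxylate, via Grignard reagent 16 (not isolated), via magnesium enolate 17 (not isolated)
Conditions: 15, Mg, THF, rt; CuBr·SMe2 (15 mol%), THF, −78 °C, add 14; then Comins' reagent, −78 to 0 °C
Reagents that add atoms: Comins' reagent, N-(5-chloropyridin-2-yl)-1,1,1-trifluoro-N-[(trifluoromethyl)sulfonyl]methanesulfonamide, Clc1ccc(nc1)N(S(=O)(=O)C(F)(F)F)S(=O)(=O)C(F)(F)F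
Why: Copper-catalysed conjugate addition to the doubly activated alkene occurs anti to the gem-dimethylcyclopropane and so sets C5 (H-5 cis to C11 as in the target), and the chelated β-keto ester enolate is trapped on oxygen as the enol triflate.

Step 11
Reactants: 18 enol triflate from step 10
Product: 19 methyl (1R,2S,7R)-4,8,8-trimethyl-2-[3-(trimethylsilyl)prop-1-en-2-yl]bicyclo[5.1.0]oct-3-ene-3-carboxylate
Conditions: MeMgBr (1.3 equiv), Fe(acac)3 (5 mol%), THF/NMP, −30 °C, 15 min
Reagents that add atoms: methylmagnesium bromide, C[Mg]Br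
Why: Iron-catalysed cross-coupling of an alkenyl triflate with a Grignard reagent (Kochi–Fürstner type) installs the C14 methyl on the tetrasubstituted alkene faster than the ester or allylsilane can react.

Step 12
Reactants: 19 methyl (1R,2S,7R)-4,8,8-trimethyl-2-[3-(trimethylsilyl)prop-1-en-2-yl]bicyclo[5.1.0]oct-3-ene-3-carboxylate
Product: 20 {(1R,2S,7R)-4,8,8-trimethyl-2-[3-(trimethylsilyl)prop-1-en-2-yl]bicyclo[5.1.0]oct-3-en-3-yl}methanol
Conditions: i-Bu2AlH (2.5 equiv), CH2Cl2, −78 °C; Rochelle salt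
Reagents that add atoms: none
Why: 1,2-Reduction of the hindered unsaturated ester to the allylic alcohol by an aluminium hydride.

Step 13
Reactants: 20 allylic alcohol from step 12
Product: 21 (1R,2S,7R)-4,8,8-trimethyl-2-[3-(trimethylsilyl)prop-1-en-2-yl]bicyclo[5.1.0]oct-3-ene-3-carbaldehyde
Conditions: MnO2 (15 equiv), CH2Cl2, rt
Reagents that add atoms: none
Why: Selective oxidation of an allylic alcohol to the enal with activated MnO2, which leaves the allylsilane alone.

Step 14
Reactants: 21 enal from step 13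
Product: 22 (1aR,5R,7aR,7bR)-1,1,4-trimethyl-7-methylidene-1a,2,3,5,6,7,7a,7b-octahydro-1H-cyclopropa[e]azulen-5-ol
Conditions: BF3·OEt2 (1.2 equiv), CH2Cl2, −78 °C; aq. NaHCO3
Reagents that add atoms: none
Why: Intramolecular Hosomi–Sakurai allylation (methylenecyclopentane annulation) closes the five-membered ring; the allylsilane sits on the α-face of C5 and attacks the complexed aldehyde antiperiplanar to C=O, so the oxygen ends on the β-face (2R) and the exocyclic C4=CH2 is formed.

Step 15
Reactants: 22 allylic alcohol from step 14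
Product: 23 (1aR,5R,7aR,7bR)-1,1,4-trimethyl-7-methylidene-1a,2,3,5,6,7,7a,7b-octahydro-1H-cyclopropa[e]azulen-5-yl methyl carbonate
Conditions: ClCO2Me, pyridine, DMAP (cat.), CH2Cl2, 0 °C
Reagents that add atoms: methyl chloroformate, COC(=O)Cl
Why: Acylation of the secondary allylic alcohol gives the carbonate leaving group for π-allyl formation, with C2 unchanged.

### Aryl fragment 31

Step 16
Reactants: 24 resorcinol
Product: 25 1,3-bis(methoxymethoxy)benzene
Conditions: MOMCl (2.5 equiv), i-Pr2NEt, CH2Cl2, 0 °C to rt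
Reagents that add atoms: chloromethyl methyl ether, COCCl
Why: Standard acetal protection of both phenols, which also supplies the directing groups needed in step 20.

Step 17
Reactants: 25 1,3-bis(methoxymethoxy)benzene
Product: 26 2-[3,5-bis(methoxymethoxy)phenyl]-4,4,5,5-tetramethyl-1,3,2-dioxaborolane
Conditions: [Ir(OMe)(cod)]2 (1.5 mol%), dtbpy (3 mol%), B2pin2 (1.0 equiv), THF, 80 °C
Reagents that add atoms: bis(pinacolato)diboron, CC1(C)OB(OC1(C)C)B1OC(C)(C)C(C)(C)O1
Why: Iridium-catalysed aromatic C–H borylation is sterically controlled and takes the only C–H that is not ortho to a substituent (C5).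

Step 18
Reactants: 26 arylboronate from step 17
Product: 27 3,5-bis(methoxymethoxy)phenol
Conditions: 30% H2O2, 2 M NaOH, THF, 0 °C to rt
Reagents that add atoms: hydrogen peroxide, OO
Why: Oxidation of the arylboronate by 1,2-migration from boron to oxygen gives the third phenolic oxygen under base, which MOM ethers tolerate.

Step 19
Reactants: 27 3,5-bis(methoxymethoxy)phenol
Product: 28 [3,5-bis(methoxymethoxy)phenoxy]tri(propan-2-yl)silane
Conditions: TIPSCl, imidazole, DMF, rt
Reagents that add atoms: chlorotri(propan-2-yl)silane, CC(C)[Si](Cl)(C(C)C)C(C)C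
Why: Silylation marks the unique oxygen (future O4') with a bulky group that is stable to base and is a poor metalation director.

Step 20
Reactants: 28 [3,5-bis(methoxymethoxy)phenoxy]tri(propan-2-yl)silane
Product: 30 2,6-bis(methoxymethoxy)-4-{[tri(propan-2-yl)silyl]oxy}benzaldehyde, via aryllithium 29 (not isolated)
Conditions: n-BuLi (1.2 equiv), TMEDA, THF, 0 °C, 1 h; DMF, 0 °C to rt; aq. NH4Cl
Reagents that add atoms: N,N-dimethylformamide, CN(C)C=O
Why: Directed ortho-metalation occurs at the carbon flanked by both MOM ethers (cooperative direction, para to the silyl ether) and DMF quench gives the aldehyde carbon that becomes C7'.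

Step 21
Reactants: 30 2,6-bis(methoxymethoxy)-4-{[tri(propan-2-yl)silyl]oxy}benzaldehyde
Product: 31 2,6-dihydroxy-4-{[tri(propan-2-yl)silyl]oxy}benzaldehyde
Conditions: 2 M HCl, MeOH, 45 °C
Reagents that add atoms: none
Why: Acid-catalysed acetal exchange removes both MOM groups while the aryl silyl ether, which is acid-stable, stays.

### Union and end game

Step 22
Reactants: 23 allylic methyl carbonate; 31 2,6-dihydroxy-4-{[tri(propan-2-yl)silyl]oxy}benzaldehyde
Product: 32 2-hydroxy-6-{[(1aR,5R,7aR,7bR)-1,1,4-trimethyl-7-methylidene-1a,2,3,5,6,7,7a,7b-octahydro-1H-cyclopropa[e]azulen-5-yl]oxy}-4-{[tri(propan-2-yl)silyl]oxy}benzaldehyde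
Conditions: 31 (2.0 equiv), Pd2(dba)3·CHCl3 (5 mol%), dppf (11 mol%), THF, 40 °C
Reagents that add atoms: none
Why: Tsuji–Trost allylic etherification: zerovalent palladium ionises the carbonate anti, the phenoxide attacks the less substituted allyl terminus C2 anti to palladium (net retention, 2R), and the two hydroxyls of 31 are equivalent so mono-allylation gives one product.

Step 23
Reactants: 32 aryl ether aldehyde from step 22
Product: 33 2-(1-hydroxy-3-methylbutyl)-3-{[(1aR,5R,7aR,7bR)-1,1,4-trimethyl-7-methylidene-1a,2,3,5,6,7,7a,7b-octahydro-1H-cyclopropa[e]azulen-5-yl]oxy}-5-{[tri(propan-2-yl)silyl]oxy}phenol (carbinol epimers)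
Conditions: i-BuMgBr (3.0 equiv), THF, −78 to 0 °C; aq. NH4Cl; Et3N-deactivated silica
Reagents that add atoms: isobutylmagnesium bromide, CC(C)C[Mg]Br
Why: Grignard addition to the salicylaldehyde (one equivalent is spent on the phenol) gives the o-hydroxybenzyl alcohol; the carbinol configuration does not matter because this carbon becomes planar in the next step.

Step 24
Reactants: 33 o-hydroxybenzyl alcohol from step 23
Product: 35 4'-O-triisopropylsilyl-3',5'-dideformyl target (bridged core with the C4–C7' bond), via o-quinone methide 34 (not isolated)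
Conditions: Fe(acac)3 (30 mol%), PhSiH3 (3 equiv), EtOH/ethylene glycol 5:1, 0.005 M, 60 °C
Reagents that add atoms: none
Why: Proposed new method: an iron hydride formed from Fe(acac)3 and PhSiH3 transfers a hydrogen atom to the 1,1-disubstituted C4=CH2 alkene (Markovnikov, far faster than to the tetrasubstituted C1=C10 alkene) to give the tertiary C4 radical and the C15 methyl, while the electron-rich o-hydroxybenzyl alcohol reversibly dehydrates in warm ethanol to o-quinone methide 34, whose exocyclic carbon C7' is captured by the tethered radical in a seven-membered ring closure driven by re-aromatisation, the phenoxyl radical then being reduced by divalent iron and protonated; the C2–O tether allows bond formation only on the β-face of C4 (4R, methyl α) and, with the aryl held anti to that methyl, the isobutyl group is expected to take the sector next to C3H2 and not the one next to C5 (7'S), both quinone methide geometries being reachable through the reversible ethanol adduct; the closest known reaction types are the iron-catalysed reductive olefin coupling (hydrogen-atom-transfer Giese addition to enones) and the iron-catalysed olefin hydroalkylation of p-quinone methides, neither shown intramolecularly on an o-quinone methide made in situ.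

Step 25
Reactants: 35 cyclised silyl ether from step 24
Product: 36 3',5'-dideformyl target (4',6'-diol)
Conditions: TBAF (1.2 equiv), AcOH (1.2 equiv), THF, 0 °C
Reagents that add atoms: none
Why: Buffered fluoride cleaves the aryl silyl ether without acid or strong base, so the allylic aryl ether, alkene and cyclopropane are untouched.

Step 26
Reactants: 36 diphenol from step 25
Product: 37 CNP0388405.1 (target)
Conditions: POCl3 (4 equiv), DMF (8 equiv), EtOAc, 0 °C to rt; then aq. NaOAc, rt
Reagents that add atoms: N,N-dimethylformamide, CN(C)C=O; water, O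
Why: Vilsmeier–Haack formylation of the phloroglucinol ring takes place twice, at C3' and C5', the only free aromatic positions and both activated by ortho/para oxygens, and hydrolysis of the two iminium salts gives the dialdehyde.

## Compound list

1 | methyl acetoacetate | COC(=O)CC(C)=O | starting material
2 | methyl 4-bromo-3-oxobutanoate | COC(=O)CC(=O)CBr | intermediate
3 | (4-methoxy-2,4-dioxobutyl)triphenylphosphonium bromide | COC(=O)CC(=O)C[P+](c1ccccc1)(c1ccccc1)c1ccccc1.[Br-] | intermediate
4 | methyl 3-oxo-4-(triphenyl-λ5-phosphanylidene)butanoate | COC(=O)CC(=O)C=P(c1ccccc1)(c1ccccc1)c1ccccc1 | intermediate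
5 | prenol (3-methylbut-2-en-1-ol) | CC(C)=CCO | starting material
6 | bromoacetyl bromide | BrCC(Br)=O | starting material
7 | 3-methylbut-2-en-1-yl bromoacetate | CC(C)=CCOC(=O)CBr | intermediate (not isolated)
8 | 3-methylbut-2-en-1-yl diazoacetate | CC(C)=CCOC(=O)C=[N+]=[N-] | intermediate
9 | (1R,5S)-6,6-dimethyl-3-oxabicyclo[3.1.0]hexan-2-one | O=C1OC[C@H]2[C@@H]1C2(C)C | intermediate
10 | (1R,5S)-6,6-dimethyl-3-oxabicyclo[3.1.0]hexan-2-ol, anomer mixture | OC1OC[C@H]2[C@@H]1C2(C)C | intermediate
11 | methyl (4E)-5-[(1R,3S)-3-(hydroxymethyl)-2,2-dimethylcyclopropyl]-3-oxopent-4-enoate | OC[C@H]1[C@@H](/C=C/C(=O)CC(=O)OC)C1(C)C | intermediate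
12 | methyl 5-[(1R,3S)-3-(hydroxymethyl)-2,2-dimethylcyclopropyl]-3-oxopentanoate | OC[C@H]1[C@@H](CCC(=O)CC(=O)OC)C1(C)C | intermediate
13 | methyl 5-[(1R,3S)-3-formyl-2,2-dimethylcyclopropyl]-3-oxopentanoate | O=C[C@H]1[C@@H](CCC(=O)CC(=O)OC)C1(C)C | intermediate (not isolated)
14 | methyl (1S,7R)-8,8-dimethyl-4-oxobicyclo[5.1.0]oct-2-ene-3-carboxylate | O=C1C(C(=O)OC)=C[C@H]2[C@@H](CC1)C2(C)C | intermediate
15 | (2-bromoprop-2-en-1-yl)trimethylsilane | BrC(=C)C[Si](C)(C)C | starting material
16 | bromo[3-(trimethylsilyl)prop-1-en-2-yl]magnesium | Br[Mg]C(=C)C[Si](C)(C)C | intermediate (not isolated)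
17 | bromomagnesium enolate of methyl (1R,2S,7R)-8,8-dimethyl-4-oxo-2-[3-(trimethylsilyl)prop-1-en-2-yl]bicyclo[5.1.0]octane-3-carboxylate | Br[Mg]OC1=C(C(=O)OC)[C@H]([C@H]2[C@@H](CC1)C2(C)C)C(=C)C[Si](C)(C)C | intermediate (not isolated)
18 | methyl (1R,2S,7R)-8,8-dimethyl-4-{[(trifluoromethyl)sulfonyl]oxy}-2-[3-(trimethylsilyl)prop-1-en-2-yl]bicyclo[5.1.0]oct-3-ene-3-carboxylate | FC(F)(F)S(=O)(=O)OC1=C(C(=O)OC)[C@H]([C@H]2[C@@H](CC1)C2(C)C)C(=C)C[Si](C)(C)C | intermediate
19 | methyl (1R,2S,7R)-4,8,8-trimethyl-2-[3-(trimethylsilyl)prop-1-en-2-yl]bicyclo[5.1.0]oct-3-ene-3-carboxylate | CC1=C(C(=O)OC)[C@H]([C@H]2[C@@H](CC1)C2(C)C)C(=C)C[Si](C)(C)C | intermediate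
20 | {(1R,2S,7R)-4,8,8-trimethyl-2-[3-(trimethylsilyl)prop-1-en-2-yl]bicyclo[5.1.0]oct-3-en-3-yl}methanol | CC1=C(CO)[C@H]([C@H]2[C@@H](CC1)C2(C)C)C(=C)C[Si](C)(C)C | intermediate
21 | (1R,2S,7R)-4,8,8-trimethyl-2-[3-(trimethylsilyl)prop-1-en-2-yl]bicyclo[5.1.0]oct-3-ene-3-carbaldehyde | CC1=C(C=O)[C@H]([C@H]2[C@@H](CC1)C2(C)C)C(=C)C[Si](C)(C)C | intermediate
22 | (1aR,5R,7aR,7bR)-1,1,4-trimethyl-7-methylidene-1a,2,3,5,6,7,7a,7b-octahydro-1H-cyclopropa[e]azulen-5-ol | CC1=C2[C@H]([C@H]3[C@@H](CC1)C3(C)C)C(=C)C[C@H]2O | intermediate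
23 | (1aR,5R,7aR,7bR)-1,1,4-trimethyl-7-methylidene-1a,2,3,5,6,7,7a,7b-octahydro-1H-cyclopropa[e]azulen-5-yl methyl carbonate | CC1=C2[C@H]([C@H]3[C@@H](CC1)C3(C)C)C(=C)C[C@H]2OC(=O)OC | intermediate
24 | resorcinol | Oc1cccc(O)c1 | starting material
25 | 1,3-bis(methoxymethoxy)benzene | COCOc1cccc(OCOC)c1 | intermediate
26 | 2-[3,5-bis(methoxymethoxy)phenyl]-4,4,5,5-tetramethyl-1,3,2-dioxaborolane | COCOc1cc(OCOC)cc(c1)B1OC(C)(C)C(C)(C)O1 | intermediate
27 | 3,5-bis(methoxymethoxy)phenol | COCOc1cc(O)cc(OCOC)c1 | intermediate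
28 | [3,5-bis(methoxymethoxy)phenoxy]tri(propan-2-yl)silane | COCOc1cc(OCOC)cc(O[Si](C(C)C)(C(C)C)C(C)C)c1 | intermediate
29 | {2,6-bis(methoxymethoxy)-4-[tri(propan-2-yl)silyloxy]phenyl}lithium | [Li]c1c(OCOC)cc(O[Si](C(C)C)(C(C)C)C(C)C)cc1OCOC | intermediate (not isolated)
30 | 2,6-bis(methoxymethoxy)-4-{[tri(propan-2-yl)silyl]oxy}benzaldehyde | O=Cc1c(OCOC)cc(O[Si](C(C)C)(C(C)C)C(C)C)cc1OCOC | intermediate
31 | 2,6-dihydroxy-4-{[tri(propan-2-yl)silyl]oxy}benzaldehyde | O=Cc1c(O)cc(O[Si](C(C)C)(C(C)C)C(C)C)cc1O | intermediate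
32 | 2-hydroxy-6-{[(1aR,5R,7aR,7bR)-1,1,4-trimethyl-7-methylidene-octahydro-1H-cyclopropa[e]azulen-5-yl]oxy}-4-{[tri(propan-2-yl)silyl]oxy}benzaldehyde | CC1=C2[C@H]([C@H]3[C@@H](CC1)C3(C)C)C(=C)C[C@H]2Oc1cc(O[Si](C(C)C)(C(C)C)C(C)C)cc(O)c1C=O | intermediate
33 | 2-(1-hydroxy-3-methylbutyl)-3-{[(1aR,5R,7aR,7bR)-1,1,4-trimethyl-7-methylidene-octahydro-1H-cyclopropa[e]azulen-5-yl]oxy}-5-{[tri(propan-2-yl)silyl]oxy}phenol, carbinol epimers | CC1=C2[C@H]([C@H]3[C@@H](CC1)C3(C)C)C(=C)C[C@H]2Oc1cc(O[Si](C(C)C)(C(C)C)C(C)C)cc(O)c1C(O)CC(C)C | intermediate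
34 | 6-(3-methylbutylidene)-5-{[(1aR,5R,7aR,7bR)-1,1,4-trimethyl-7-methylidene-octahydro-1H-cyclopropa[e]azulen-5-yl]oxy}-3-{[tri(propan-2-yl)silyl]oxy}cyclohexa-2,4-dien-1-one, E/Z mixture | CC1=C2[C@H]([C@H]3[C@@H](CC1)C3(C)C)C(=C)C[C@H]2OC1=CC(O[Si](C(C)C)(C(C)C)C(C)C)=CC(=O)C1=CCC(C)C | intermediate (not isolated)
35 | (2R,4R,5R,6R,7R,7'S) bridged core: target without the two formyl groups, 4'-O-triisopropylsilyl, 6'-OH | CC1=C2[C@H]([C@H]3[C@@H](CC1)C3(C)C)[C@]1(C)C[C@H]2Oc2cc(O[Si](C(C)C)(C(C)C)C(C)C)cc(O)c2[C@H]1CC(C)C | intermediate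
36 | (2R,4R,5R,6R,7R,7'S) bridged core: target without the two formyl groups, 4',6'-diol | CC1=C2[C@H]([C@H]3[C@@H](CC1)C3(C)C)[C@]1(C)C[C@H]2Oc2cc(O)cc(O)c2[C@H]1CC(C)C | intermediate
37 | CNP0388405.1, (2R,4R,5R,6R,7R,7'S) | CC1=C2[C@H]([C@H]3[C@@H](CC1)C3(C)C)[C@]1(C)C[C@H]2Oc2c(C=O)c(O)c(C=O)c(O)c2[C@H]1CC(C)C | target

## Step count and risks

Total step count: 26. Longest linear sequence: 17 (steps 4–15, then 22–26; the path from methyl acetoacetate through steps 1–3, 7–15 and 22–26 is also 17).

**Step 24 (the proposed radical/quinone methide cyclisation).** It may fail through simple reduction of the C4 radical or of the quinone methide, through hetero-Diels–Alder capture of the quinone methide by the alkene, or through poor control at C7'. The fallback uses the known iron-hydride reductive olefin–enone coupling and sets out from aldehyde 32. Wittig reaction with 1-(triphenylphosphoranylidene)propan-2-one (toluene, 80 °C) gives (3E)-4-[2-hydroxy-6-(terpenyloxy)-4-(triisopropylsilyloxy)phenyl]but-3-en-2-one F8. Fe(acac)3/PhSiH3 in EtOH/ethylene glycol at 60 °C then adds the C4 radical to the enone β-carbon C7' and gives the bridged methyl ketone F9, the analogue of 35 that carries CH2C(=O)CH3 at C7'. Methylenation with excess Ph3P=CH2 in THF gives the 2-methylprop-2-enyl compound F10, and hydrogenation of that 1,1-disubstituted alkene with H2 and RhCl(PPh3)3, which leaves the tetrasubstituted C1=C10 alkene, comes back to the route at 35.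

**Step 22 (palladium-catalysed etherification).** Ionisation of a carbonate next to a tetrasubstituted alkene may be slow, and β-hydride elimination to dienes, attack at C10 or re-ionisation of the aryl ether can compete. The fallback replaces the π-allyl chemistry by two Mitsunobu inversions and sets out from alcohol 22. 4-Nitrobenzoic acid, DIAD and PPh3 give the inverted (1aR,5S,7aR,7bR)-4-nitrobenzoate F6; K2CO3 in MeOH frees the (5S)-alcohol F7; a second Mitsunobu reaction of F7 with phenol 31 (DIAD, PPh3, toluene) inverts C2 again and comes back to the route at 32.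

**Step 7 (Wittig reaction on the lactol).** The ring-opened aldehyde is present only in small amount and the product hydroxy enone can close by oxa-Michael addition to a tetrahydrofuran. The fallback keeps the hydroxyl masked and sets out from lactone 9. Opening with MeNH(OMe)·HCl and i-PrMgCl (THF, −20 °C) gives the hydroxy Weinreb amide F1, silylated in the same flask (TESCl, imidazole) to the triethylsilyl ether F2. i-Bu2AlH at −78 °C gives (1R,3S)-2,2-dimethyl-3-{[(triethylsilyl)oxy]methyl}cyclopropane-1-carbaldehyde F3, and Wittig reaction with 4 gives the silyl-protected E-enone F4. Stryker's reagent [(Ph3P)CuH]6 gives the saturated silyl ether F5, and HF·pyridine removes the silyl group and comes back to the route at 12.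

## Further compounds

F1 | step 7 | (1R,3S)-3-(hydroxymethyl)-N-methoxy-N,2,2-trimethylcyclopropane-1-carboxamide | OC[C@H]1[C@@H](C(=O)N(C)OC)C1(C)C
F2 | step 7 | (1R,3S)-N-methoxy-N,2,2-trimethyl-3-{[(triethylsilyl)oxy]methyl}cyclopropane-1-carboxamide | CC[Si](CC)(CC)OC[C@H]1[C@@H](C(=O)N(C)OC)C1(C)C
F3 | step 7 | (1R,3S)-2,2-dimethyl-3-{[(triethylsilyl)oxy]methyl}cyclopropane-1-carbaldehyde | CC[Si](CC)(CC)OC[C@H]1[C@@H](C=O)C1(C)C
F4 | step 7 | methyl (4E)-5-[(1R,3S)-2,2-dimethyl-3-{[(triethylsilyl)oxy]methyl}cyclopropyl]-3-oxopent-4-enoate | CC[Si](CC)(CC)OC[C@H]1[C@@H](/C=C/C(=O)CC(=O)OC)C1(C)C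
F5 | step 7 | methyl 5-[(1R,3S)-2,2-dimethyl-3-{[(triethylsilyl)oxy]methyl}cyclopropyl]-3-oxopentanoate | CC[Si](CC)(CC)OC[C@H]1[C@@H](CCC(=O)CC(=O)OC)C1(C)C
F6 | step 22 | (1aR,5S,7aR,7bR)-1,1,4-trimethyl-7-methylidene-1a,2,3,5,6,7,7a,7b-octahydro-1H-cyclopropa[e]azulen-5-yl 4-nitrobenzoate | CC1=C2[C@H]([C@H]3[C@@H](CC1)C3(C)C)C(=C)C[C@@H]2OC(=O)c1ccc(cc1)[N+](=O)[O-]
F7 | step 22 | (1aR,5S,7aR,7bR)-1,1,4-trimethyl-7-methylidene-1a,2,3,5,6,7,7a,7b-octahydro-1H-cyclopropa[e]azulen-5-ol | CC1=C2[C@H]([C@H]3[C@@H](CC1)C3(C)C)C(=C)C[C@@H]2O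
F8 | step 24 | (3E)-4-[2-hydroxy-6-{[(1aR,5R,7aR,7bR)-1,1,4-trimethyl-7-methylidene-octahydro-1H-cyclopropa[e]azulen-5-yl]oxy}-4-{[tri(propan-2-yl)silyl]oxy}phenyl]but-3-en-2-one | CC1=C2[C@H]([C@H]3[C@@H](CC1)C3(C)C)C(=C)C[C@H]2Oc1cc(O[Si](C(C)C)(C(C)C)C(C)C)cc(O)c1/C=C/C(C)=O
F9 | step 24 | analogue of 35 with a 2-oxopropyl group at C7' in place of isobutyl | CC1=C2[C@H]([C@H]3[C@@H](CC1)C3(C)C)[C@]1(C)C[C@H]2Oc2cc(O[Si](C(C)C)(C(C)C)C(C)C)cc(O)c2[C@H]1CC(C)=O
F10 | step 24 | analogue of 35 with a 2-methylprop-2-enyl group at C7' in place of isobutyl | CC1=C2[C@H]([C@H]3[C@@H](CC1)C3(C)C)[C@]1(C)C[C@H]2Oc2cc(O[Si](C(C)C)(C(C)C)C(C)C)cc(O)c2[C@H]1CC(C)=C
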